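**Plan**
- Retrosynthesis: the first cut is the C12–C13 CH2–CH2 bond of the 25-membered lactone ring (C1 = carbonyl carbon, C24 = OCH2); the second is the ester C1–O bond.
- Enabling feature: C12–C13 is the midpoint of the unbranched 24-carbon chain. Both cuts therefore leave ω-bromo C12 halves that are two oxidation levels of one building block. The ring to be closed is a strain-free 25-membered ring whose only function is the ester.
- Forward: 12-bromododecanoic acid is partly reduced to the bromo alcohol, the two halves are joined at the ester, and the only ring is then closed by a nickel-catalysed reductive C(sp3)–C(sp3) coupling of the two primary C–Br ends. The bromides leave in that step, so no helper group remains to be removed.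
- Stereochemistry: the target has no stereocentre and no double bond, so nothing has to be set.

Key step: step 3

Remark: 12-bromododecan-1-ol is also an article of commerce; it is made here from 1 so that a single C12 building block supplies both halves.

**Step 1**
Reactants: 1 12-bromododecanoic acid
Product: 3 12-bromododecan-1-ol, via tris(12-bromododecyloxy)boroxine 2 (not isolated)
Conditions: BH3·THF (1.2 equiv), THF, 0 °C to rt; then H2O
Reagents that add atoms: none
Why: Borane reduces a free carboxylic acid through the acyloxyborane and the trialkoxyboroxine far faster than it touches a primary C–Br bond, so only the carboxyl end should be taken to the alcohol (chemoselective borane reduction of a carboxylic acid).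

**Step 2**
Reactants: 1 12-bromododecanoic acid; 3 12-bromododecan-1-ol
Product: 4 12-bromododecyl 12-bromododecanoate
Conditions: p-TsOH·H2O (5 mol%), toluene, reflux, Dean–Stark trap
Reagents that add atoms: none
Why: Fischer esterification of an unhindered acid with a primary alcohol should be driven to completion by azeotropic removal of water, and both primary bromides are inert to p-TsOH in hot toluene.

**Step 3**
Reactants: 4 12-bromododecyl 12-bromododecanoate
Product: 5 24-tetracosanolide (oxacyclopentacosan-2-one)
Conditions: NiCl2(CH3OCH2CH2OCH3) (5 mol%), 4,4',4''-tri-tert-butyl-2,2':6',2''-terpyridine (6 mol%), Mn powder (4 equiv), DMA/THF, 40 °C; 4 added by syringe pump over 24 h, final concentration ca. 2 mM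
Reagents that add atoms: none
Why: Proposed new method: the closest known reaction type is the (terpyridine)nickel-catalysed reductive homocoupling of unactivated primary alkyl bromides with Mn as terminal reductant, which is known between two molecules and within dihalides that close common-sized rings but has not been shown for a macrocycle. In the mechanism a low-valent (terpyridine)nickel species formed by Mn reduction takes up one C–Br terminus of 4 as a monovalent alkylnickel complex, this complex abstracts the bromine atom of the second terminus, and the primary radical so formed recombines at the same metal to give a trivalent dialkylnickel bromide in which nickel is part of a 26-membered metallacycle. C(sp3)–C(sp3) reductive elimination contracts this metallacycle to the 25-membered lactone and forms the central CH2–CH2 bond, so the ring is closed end to end between two primary carbons (a macrocyclisation by ring contraction at the metal, not an exo or endo addition), and Mn returns the monovalent nickel bromide to the cycle. No stereocentre is formed. The step needs ring closure to win over chain growth between molecules and over hydrodebromination or β-hydride elimination: slow addition keeps free 4 far below the effective molarity of a strain-free 25-membered ring, the tridentate ligand leaves no cis site for β-hydride elimination, and the substrate secures the rest because its two primary bromides are alike (any pairing of ends is productive, no cross-selectivity is needed), the chain is unbranched and the ester is inert to Mn and to low-valent nickel.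

**Compound list**
1 | 12-bromododecanoic acid | OC(=O)CCCCCCCCCCCBr | starting material
2 | tris(12-bromododecyloxy)boroxine | BrCCCCCCCCCCCCOB1OB(OCCCCCCCCCCCCBr)OB(OCCCCCCCCCCCCBr)O1 | intermediate
3 | 12-bromododecan-1-ol | OCCCCCCCCCCCCBr | intermediate
4 | 12-bromododecyl 12-bromododecanoate | BrCCCCCCCCCCCC(=O)OCCCCCCCCCCCCBr | intermediate
5 | 24-tetracosanolide (oxacyclopentacosan-2-one), achiral | O=C1CCCCCCCCCCCCCCCCCCCCCCCO1 | target

**Step count and risks**
Total step count: 3. Longest linear sequence: 3 steps (1 → 3 → 4 → 5).

Steps most likely to fail:

1. Step 3. Three processes could defeat it. Coupling between molecules could give chain growth instead of ring closure. The two ends of one molecule could be activated at two separate nickel centres and then lost by protodemetalation (hydrodebromination). β-Hydride elimination could give terminal olefins. The fallback uses known chemistry only and forms the same bond first as a double bond. It sets out from 4. Heating 4 with PPh3 (2.2 equiv) in MeCN at reflux should give the bis(triphenylphosphonium) dibromide F1. Double deprotonation with NaN(SiMe3)2 (2.1 equiv) in THF at −78 °C, where ylide formation is much faster than ester enolisation, followed by Wittig reaction with gaseous formaldehyde from cracked paraformaldehyde, should give tridec-12-en-1-yl tridec-12-enoate F2. Ring-closing metathesis with the second-generation Grubbs catalyst RuCl2(=CHPh)(PCy3)(H2IMes) in CH2Cl2 at ca. 2 mM and 40 °C should close the ring at C12=C13 with loss of ethene and give oxacyclopentacos-13-en-2-one F3 as an E/Z mixture. Both isomers converge on hydrogenation (H2, Pd/C, EtOAc, rt), which comes back to the route at 5.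

2. Step 2. The equilibrium condensation could stall short of completion, leaving acid and alcohol that are hard to separate from the waxy ester. Acid-mediated self-etherification of the alcohol is a minor competing process. The fallback replaces the equilibrium by an irreversible acyl transfer. It sets out from 1, which with oxalyl chloride and catalytic DMF in CH2Cl2 should give 12-bromododecanoyl chloride F4. Acylation of 3 with F4 and pyridine in CH2Cl2 at 0 °C comes back to the route at 4.

3. Step 1. The reduction could stop at partly reduced boron esters, or slow hydride attack at the C–Br bond could occur on prolonged exposure to excess borane. The fallback changes the substrate class and the hydride type. It sets out from 1, which with MeOH and catalytic H2SO4 at reflux should give methyl 12-bromododecanoate F5. Reduction of F5 with i-Bu2AlH (2.2 equiv) in CH2Cl2 at −78 to 0 °C, which leaves primary alkyl bromides untouched, comes back to the route at 3.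

**Further compounds**
F1 | step 3 | [12-oxo-12-(12-(triphenylphosphonio)dodecyloxy)dodecyl]triphenylphosphonium dibromide | [Br-].[Br-].O=C(CCCCCCCCCCC[P+](c1ccccc1)(c1ccccc1)c1ccccc1)OCCCCCCCCCCCC[P+](c1ccccc1)(c1ccccc1)c1ccccc1
F2 | step 3 | tridec-12-en-1-yl tridec-12-enoate | C=CCCCCCCCCCCC(=O)OCCCCCCCCCCCC=C
F3 | step 3 | oxacyclopentacos-13-en-2-one (E/Z mixture) | O=C1CCCCCCCCCCC=CCCCCCCCCCCCO1
F4 | step 2 | 12-bromododecanoyl chloride | O=C(Cl)CCCCCCCCCCCBr
F5 | step 1 | methyl 12-bromododecanoate | COC(=O)CCCCCCCCCCCBr
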